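**Retrosynthetic overview**
1. The C26 acyl chain is C22 (1-bromodocosane 1) + C3 (2-phenylethyl acrylate 2, which already carries the finished ester) + C1 (one CO ligand of Na2Fe(CO)4). This fixes the even/odd carbon count using cheap even-chain stock.
2. The key disconnection is C3–C4, made by umpolung. Alkyl ferrate 3 inserts CO, which also makes C4–C5, to give acyl ferrate 4, an acyl anion equivalent. Its acyl carbon joins the β-carbon of 2, two carbons that are both natural electrophiles, via 5 to give 4-oxo ester 6.
3. The last disconnection is a functional-group change only. The C4 ketone of 6 is removed through tosylhydrazone 7 (then 8 and 9 in the flask) to give target 10.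
4. No ring is formed (the phenyl ring is bought in 2), and there is no stereocentre to set.

Assumption: the SMILES has no stereocentre and no double-bond geometry, so the target is achiral and is made as such.

**Step 1**
Reactants: 1 1-bromodocosane; 2 2-phenylethyl acrylate
Product: 6 2-phenylethyl 4-oxohexacosanoate, via sodium docosyl(tetracarbonyl)ferrate 3 (not isolated), via sodium tricosanoyl(tricarbonyl)ferrate 4 (not isolated), via sodium tricarbonyl(1,4-dioxo-1-phenethyloxyhexacosan-2-yl)ferrate 5 (not isolated)
Conditions: Na2Fe(CO)4·1.5 dioxane (1.0 equiv), 1 (1.05 equiv), THF, Ar, 25 → 40 °C, 3 h; then 2 (1.3 equiv), 25 °C, 12 h; then AcOH (excess), 0 °C → rt, air, filtration through SiO2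
Reagents that add atoms: disodium tetracarbonylferrate, Na2Fe(CO)4 (one CO ligand becomes the C4 carbonyl), [Na+].[Na+].O=C=[Fe-2](=C=O)(=C=O)=C=O
Why: The ferrate dianion displaces the primary bromide (SN2) to give 3, sodium-ion-assisted alkyl migration to CO unmasks the unsaturated acyl ferrate 4 as an acyl anion equivalent, its acyl carbon (future C4) is delivered to the electrophilic β-carbon of coordinated 2 (future C3) by olefin insertion to give 5, and AcOH protonates C2, which is the known Collman-type carbonylative conjugate acylation of Michael acceptors by alkyltetracarbonylferrates (the stoichiometric organometallic counterpart of a Stetter reaction); esters are inert to these soft ferrates and no stereocentre remains in 6.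

**Step 2**
Reactants: 6 2-phenylethyl 4-oxohexacosanoate
Product: 10 2-phenylethyl hexacosanoate, via tosylhydrazone 7 (not isolated), via N-boryl tosylhydrazide 8 (not isolated), via monoalkyl diazene 9 (not isolated)
Conditions: TsNHNH2 (1.1 equiv), THF–EtOH, 60 °C, 4 h, evaporate (PhMe azeotrope); catecholborane (2.0 equiv), CHCl3, 0 °C → rt, 2 h; NaOAc·3H2O (3 equiv), reflux, 1 h
Reagents that add atoms: none
Why: This is a Caglioti-type tosylhydrazone deoxygenation in its catecholborane (Kabalka) form, in which condensation gives 7, catecholborane hydroborates only the C=N bond (esters are untouched at 0 °C) to give 8 whose nitrogen stays boron-bound and so cannot lactamise onto the γ-ester, acetate then triggers loss of sulfinate to diazene 9, and 9 expels N2 with hydrogen transfer to C4, so the transient racemic C4 centre ends as a CH2 group and the achiral target results.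

**Compound list**
1 | 1-bromodocosane (behenyl bromide) | CCCCCCCCCCCCCCCCCCCCCCBr | starting material
2 | 2-phenylethyl acrylate (2-phenylethyl prop-2-enoate) | C=CC(=O)OCCc1ccccc1 | starting material
3 | sodium docosyl(tetracarbonyl)ferrate, Na[Fe(CO)4(C22H45)] | CCCCCCCCCCCCCCCCCCCCCC[Fe-](=C=O)(=C=O)(=C=O)=C=O.[Na+] | intermediate (not isolated)
4 | sodium tricosanoyl(tricarbonyl)ferrate, Na[Fe(CO)3(COC22H45)], the acyl anion equivalent | CCCCCCCCCCCCCCCCCCCCCCC(=O)[Fe-](=C=O)(=C=O)=C=O.[Na+] | intermediate (not isolated)
5 | sodium tricarbonyl(1,4-dioxo-1-phenethyloxyhexacosan-2-yl)ferrate, iron bound at C2 of the keto ester, racemic at C2 | CCCCCCCCCCCCCCCCCCCCCCC(=O)CC(C(=O)OCCc1ccccc1)[Fe-](=C=O)(=C=O)=C=O.[Na+] | intermediate (not isolated)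
6 | 2-phenylethyl 4-oxohexacosanoate | CCCCCCCCCCCCCCCCCCCCCCC(=O)CCC(=O)OCCc1ccccc1 | intermediate (isolated)
7 | 2-phenylethyl 4-(2-tosylhydrazinylidene)hexacosanoate, E/Z mixture at C=N | CCCCCCCCCCCCCCCCCCCCCCC(CCC(=O)OCCc1ccccc1)=NNS(=O)(=O)c1ccc(C)cc1 | intermediate (not isolated)
8 | 2-phenylethyl 4-[1-(1,3,2-benzodioxaborol-2-yl)-2-tosylhydrazinyl]hexacosanoate, racemic at C4 | CCCCCCCCCCCCCCCCCCCCCCC(CCC(=O)OCCc1ccccc1)N(B1Oc2ccccc2O1)NS(=O)(=O)c1ccc(C)cc1 | intermediate (not isolated)
9 | 2-phenylethyl 4-diazenylhexacosanoate, racemic at C4 | CCCCCCCCCCCCCCCCCCCCCCC(CCC(=O)OCCc1ccccc1)N=N | intermediate (not isolated)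
10 | 2-phenylethyl hexacosanoate (phenylethyl n-hexacosanoate), achiral | CCCCCCCCCCCCCCCCCCCCCCCCCC(=O)OCCc1ccccc1 | target

**Total step count:** 2
**Longest linear sequence:** 2

**Steps most likely to fail.** The route has only two steps. Both are ranked, and step 1 is entered twice because it has two independent failure modes.

First, step 1 at the conjugate acylation stage (4 to 5). The acrylate may oligomerise on the iron enolate. Alternatively, 3 and 4 may survive until the quench and give docosane or the aldehyde instead of 6. The fallback sets out from 1 and replaces stoichiometric iron by organocatalytic carbonyl umpolung. Magnesium in THF converts 1 into docosylmagnesium bromide F1. DMF formylates this to tricosanal F2. A Stetter reaction then adds the aldehyde carbon to 2, using 3-benzyl-5-(2-hydroxyethyl)-4-methylthiazolium chloride (15 mol %) and Et3N in dioxane–EtOH at 80 °C. The fallback comes back to the route at 6.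

Second, step 2. Residual ketone would be reduced and lactonise with loss of 2-phenylethanol. If boron is lost early from 8, the γ-nitrogen could close to an N-amino lactam. The fallback sets out from 6 and avoids all C4–O and C4–N intermediates. 1,2-Ethanedithiol with BF3·OEt2 in CH2Cl2 gives 2-phenylethyl 3-(2-docosyl-1,3-dithiolan-2-yl)propanoate F3. Raney Ni in refluxing EtOH–THF (Mozingo desulfurisation) then strips the sulfur. The phenethyl ester and the arene are untouched. The fallback comes back to the route at 10.

Third, step 1 at the formation and handling of 3. Na2Fe(CO)4 is pyrophoric, and the SN2 reaction on the waxy bromide is slow in THF. The fallback sets out from 1 and 2 and swaps the two-electron iron chemistry for a radical chain with CO gas as the C1 source. The conditions are (Me3Si)3SiH, AIBN, CO (80 atm), benzene, 80 °C, with 1 dilute and 2 at 1.2 equiv. The docosyl radical traps CO, and the nucleophilic acyl radical adds to the β-carbon of 2. The direct Giese by-product (a C25 ester) is much less polar than the keto ester and is removed by chromatography. This fallback makes no new isolable compound (F0) and comes back to the route at 6.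

**Further compounds**
F1 | step 1 | docosylmagnesium bromide | CCCCCCCCCCCCCCCCCCCCCC[Mg]Br
F2 | step 1 | tricosanal | CCCCCCCCCCCCCCCCCCCCCCC=O
F3 | step 2 | 2-phenylethyl 3-(2-docosyl-1,3-dithiolan-2-yl)propanoate | CCCCCCCCCCCCCCCCCCCCCCC1(CCC(=O)OCCc2ccccc2)SCCS1
F0 | step 1 | none | none
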